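The carbocycle is numbered C1 (bears the side chain), C2 (CH2), C3–C4 (epoxide, CH3 on C4), C5 (C=O), C6 (CH–O-tigloyl). Everything rests on cutting C1–C6. The acyloin C5(=O)–C6H(O), lying next to the C3–C4 epoxide, is read as the product of an α-ketol shift fed by an epoxide migration. The precursor is a cyclopentane, a 3-hydroxy-1,2-epoxycyclopentane-1-carbaldehyde made by contracting (S)-carvone, whose carbonyl oxygen ends as the epoxide oxygen. One alkoxide moves the epoxide to C3–C4, unmasks a tertiary α-alkoxy aldehyde, and pushes C1 from C5 onto the formyl carbon. The six-membered ring, the ketone, the epoxide and the C4 and C6 stereocentres arise in one flask, and the C6 alkoxide is trapped as the tiglate.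

Key step: step 8

Remark on the chemistry: alcohol 17 is formed and carried on as a mixture of epimers at the new carbinol carbon. This carbon becomes the side-chain ketone in step 11.

Step 1
Reactants: 1 (S)-(+)-carvone
Product: 2 (1S,5S)-cis-carveol
Conditions: NaBH4, CeCl3·7H2O, MeOH, −20 °C
Reagents that add atoms: none
Why: Luche reduction delivers hydride 1,2 along the axial trajectory of the half-chair with equatorial isopropenyl, so the new C–O bond (later C3–O of the target) should lie cis to the isopropenyl group.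

Step 2
Reactants: 2 (1S,5S)-cis-carveol
Product: 3 (1S,2S,4R,6R)-1-methyl-4-(prop-1-en-2-yl)-7-oxabicyclo[4.1.0]heptan-2-ol
Conditions: VO(acac)2 (cat.), t-BuOOH (decane), CH2Cl2, 0 °C to rt
Reagents that add atoms: tert-butyl hydroperoxide, CC(C)(C)OO
Why: Vanadium-catalysed hydroxyl-directed epoxidation should oxidise only the allylic ring alkene, syn to the hydroxyl, and spare the isopropenyl group; the two new centres are erased in step 4.

Step 3
Reactants: 3 epoxy alcohol
Product: 4 tert-butyldimethylsilyl ether of 3
Conditions: TBSCl, imidazole, DMF, rt to 40 °C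
Reagents that add atoms: tert-butyldimethylsilyl chloride, CC(C)(C)[Si](C)(C)Cl
Why: Silyl ether formation masks the carbinol so that the glycol cleavage of step 4 cannot also cut the bond between the carbinol carbon and the methyl-bearing carbon; no stereocentre is touched.

Step 4
Reactants: 4 epoxy silyl ether
Product: 5 (3R,5S)-5-(tert-butyldimethylsilyloxy)-6-oxo-3-(prop-1-en-2-yl)heptanal
Conditions: H5IO6, THF–Et2O, 0 °C to rt
Reagents that add atoms: orthoperiodic acid, O=I(O)(O)(O)(O)O
Why: Acid-assisted hydrolysis of the trisubstituted epoxide followed by Malaprade glycol cleavage in one flask should open the carvone ring to the keto aldehyde, leaving the 1,1-disubstituted alkene and both stereocentres unchanged.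

Step 5
Reactants: 5 keto aldehyde
Product: 6 (3S,5S)-3-(tert-butyldimethylsilyloxy)-2-methyl-5-(prop-1-en-2-yl)cyclopent-1-ene-1-carbaldehyde
Conditions: piperidine (cat.), AcOH (cat.), toluene, 60 °C
Reagents that add atoms: none
Why: Enamine-catalysed intramolecular aldol condensation lets the aldehyde α-carbon attack the methyl ketone (five-membered ring, 5-enolexo-exo-trig), and dehydration should give the tetrasubstituted enal with both existing centres retained.

Step 6
Reactants: 6 silyloxy enal
Product: 7 (1S,2S,4S,5R)-4-(tert-butyldimethylsilyloxy)-5-methyl-2-(prop-1-en-2-yl)-6-oxabicyclo[3.1.0]hexane-1-carbaldehyde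
Conditions: 30% H2O2, NaOH (cat.), MeOH, 0 °C
Reagents that add atoms: hydrogen peroxide, OO
Why: Weitz–Scheffer epoxidation touches only the electron-poor enal, and hydroperoxide should add from the ring face opposite to both the silyloxy and the isopropenyl groups, placing the oxirane trans to the C3 oxygen as step 8 requires.

Step 7
Reactants: 7 silyloxy epoxy aldehyde
Product: 8 (1S,2S,4S,5R)-4-hydroxy-5-methyl-2-(prop-1-en-2-yl)-6-oxabicyclo[3.1.0]hexane-1-carbaldehyde
Conditions: HF·pyridine, pyridine, THF, 0 °C to rt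
Reagents that add atoms: none
Why: Buffered fluoride desilylation frees the alcohol without ever forming its alkoxide, so the cascade of step 8 should not start early; no stereocentre is touched.

Step 8
Reactants: 8 hydroxy epoxy aldehyde; 9 tigloyl chloride
Product: 12 (1S,3S,4S,6S)-1-methyl-2-oxo-4-(prop-1-en-2-yl)-7-oxabicyclo[4.1.0]heptan-3-yl (E)-2-methylbut-2-enoate, via migrated epoxy hydroxy aldehyde 10 (not isolated), via ring-enlarged hydroxy ketone 11 (not isolated)
Conditions: NaH (1.05 equiv), THF, 0 °C to rt; then 9, 0 °C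
Reagents that add atoms: none
Why: The C3 alkoxide attacks C4 from the face opposite to the C4–C5 oxirane oxygen (Payne rearrangement) and releases the tertiary C5 alkoxide of 10, which collapses to the C5 ketone while the C5–C1 ring bond shifts to the formyl carbon C6 (α-ketol rearrangement), and the C6 alkoxide of 11 is then acylated by 9. The closest known reaction types are the base-induced epoxide migration of 2,3-epoxy alcohols and the acyloin ring enlargement of 1-hydroxycycloalkanecarbaldehydes and of 17-hydroxy-20-keto steroids. The new oxirane closes in the 3-exo-tet mode, whereas the six-membered ring is not closed by cyclisation but grows from the cyclopentane through a suprafacial 1,2-shift of a ring bond. C3 keeps the carveol configuration, C4 is inverted by the backside attack so that the epoxide ends cis to the isopropenyl group, C1 migrates with retention, and C6 is set by the sodium chelate that holds the C5–O and C6=O bonds syn, which places the C6 oxygen equatorial and trans to the isopropenyl group, the arrangement that enolate equilibration would favour as well. The step needs migration of C1 rather than C4, which is secured because C1 is a secondary allylic carbon whereas C4 is an oxirane carbon with high s character and an electron-withdrawing oxygen. The uphill epoxide equilibrium (tetrasubstituted to trisubstituted oxirane) is drained by the irreversible aldehyde-to-ketone shift and the strain relief on going from the five-membered to the six-membered ring.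

Step 9
Reactants: 12 epoxy keto tiglate
Product: 13 (1S,3S,4S,6S)-1-methyl-2-oxo-4-(3-oxoprop-1-en-2-yl)-7-oxabicyclo[4.1.0]heptan-3-yl (E)-2-methylbut-2-enoate
Conditions: SeO2, 1,4-dioxane, 70 °C
Reagents that add atoms: selenium dioxide, O=[Se]=O
Why: Riley allylic oxidation (ene reaction, then [2,3]-sigmatropic shift) should select the only electron-rich alkene, and within it the open methyl group rather than the ring methine shielded by the acyloxy carbon, and carry it to the enal.

Step 10
Reactants: 13 enal; 14 2-methyl-2-(trimethylsilyloxy)but-3-yne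
Product: 17 (1S,3S,4S,6S)-4-[(4E)-3-hydroxy-6-methyl-6-(trimethylsilyloxy)hepta-1,4-dien-2-yl]-1-methyl-2-oxo-7-oxabicyclo[4.1.0]heptan-3-yl (E)-2-methylbut-2-enoate, via alkenylzirconocene chloride 15 (not isolated), via alkenyl(methyl)zinc 16 (not isolated)
Conditions: 14, Cp2Zr(H)Cl, CH2Cl2, rt; Me2Zn, toluene, −65 °C; then 13, 0 °C; aq NaHCO3
Reagents that add atoms: none
Why: Syn hydrozirconation of the terminal alkyne fixes the E geometry, and zirconium-to-zinc transmetalation gives an alkenylzinc that should add 1,2 to the aldehyde but not to the hindered ketone, ester or epoxide; the new carbinol centre is uncontrolled and is erased in step 11.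

Step 11
Reactants: 17 bis-allylic alcohol
Product: 19 target CNP0263368.1, via silylated dienone 18 (not isolated)
Conditions: Dess–Martin periodinane, CH2Cl2, 0 °C to rt; then AcOH–THF–H2O, rt
Reagents that add atoms: none
Why: Dess–Martin oxidation should turn the bis-allylic alcohol into the cross-conjugated dienone without base, and mild acid hydrolysis then removes the tertiary trimethylsilyl ether; no stereocentre is touched.

Compound list
1 | (S)-(+)-carvone, (5S)-2-methyl-5-(prop-1-en-2-yl)cyclohex-2-en-1-one | CC1=CC[C@H](C(C)=C)CC1=O | starting material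
2 | (+)-cis-carveol, (1S,5S)-2-methyl-5-(prop-1-en-2-yl)cyclohex-2-en-1-ol, OH cis to isopropenyl | CC1=CC[C@H](C(C)=C)C[C@@H]1O | intermediate
3 | (1S,2S,4R,6R)-1-methyl-4-(prop-1-en-2-yl)-7-oxabicyclo[4.1.0]heptan-2-ol, oxirane O, OH and isopropenyl on one face | C[C@@]12O[C@@H]1C[C@H](C(C)=C)C[C@@H]2O | intermediate
4 | tert-butyldimethylsilyl ether of 3, configuration unchanged | C[C@@]12O[C@@H]1C[C@H](C(C)=C)C[C@@H]2O[Si](C)(C)C(C)(C)C | intermediate
5 | (3R,5S)-5-(tert-butyldimethylsilyloxy)-6-oxo-3-(prop-1-en-2-yl)heptanal | CC(=O)[C@@H](O[Si](C)(C)C(C)(C)C)C[C@@H](C(C)=C)CC=O | intermediate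
6 | (3S,5S)-3-(tert-butyldimethylsilyloxy)-2-methyl-5-(prop-1-en-2-yl)cyclopent-1-ene-1-carbaldehyde, silyloxy cis to isopropenyl | O=CC1=C(C)[C@@H](O[Si](C)(C)C(C)(C)C)C[C@H]1C(C)=C | intermediate
7 | (1S,2S,4S,5R)-4-(tert-butyldimethylsilyloxy)-5-methyl-2-(prop-1-en-2-yl)-6-oxabicyclo[3.1.0]hexane-1-carbaldehyde, oxirane trans to silyloxy and isopropenyl | O=C[C@@]12O[C@]1(C)[C@@H](O[Si](C)(C)C(C)(C)C)C[C@H]2C(C)=C | intermediate
8 | (1S,2S,4S,5R)-4-hydroxy-5-methyl-2-(prop-1-en-2-yl)-6-oxabicyclo[3.1.0]hexane-1-carbaldehyde | O=C[C@@]12O[C@]1(C)[C@@H](O)C[C@H]2C(C)=C | intermediate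
9 | tigloyl chloride, (E)-2-methylbut-2-enoyl chloride | ClC(=O)/C(C)=C/C | starting material
10 | (1S,2S,3S,5S)-2-hydroxy-1-methyl-3-(prop-1-en-2-yl)-6-oxabicyclo[3.1.0]hexane-2-carbaldehyde, present as its sodium alkoxide | O=C[C@@]1(O)[C@@]2(C)O[C@H]2C[C@H]1C(C)=C | intermediate
11 | (1S,3S,4S,6S)-3-hydroxy-1-methyl-4-(prop-1-en-2-yl)-7-oxabicyclo[4.1.0]heptan-2-one, present as its sodium alkoxide | C=C(C)[C@@H]1C[C@@H]2O[C@]2(C)C(=O)[C@H]1O | intermediate
12 | (1S,3S,4S,6S)-1-methyl-2-oxo-4-(prop-1-en-2-yl)-7-oxabicyclo[4.1.0]heptan-3-yl (E)-2-methylbut-2-enoate | C=C(C)[C@@H]1C[C@@H]2O[C@]2(C)C(=O)[C@H]1OC(=O)/C(C)=C/C | intermediate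
13 | (1S,3S,4S,6S)-1-methyl-2-oxo-4-(3-oxoprop-1-en-2-yl)-7-oxabicyclo[4.1.0]heptan-3-yl (E)-2-methylbut-2-enoate | C=C(C=O)[C@@H]1C[C@@H]2O[C@]2(C)C(=O)[C@H]1OC(=O)/C(C)=C/C | intermediate
14 | 2-methyl-2-(trimethylsilyloxy)but-3-yne | C#CC(C)(C)O[Si](C)(C)C | starting material
15 | chlorobis(cyclopentadienyl)[(E)-3-methyl-3-(trimethylsilyloxy)but-1-enyl]zirconium | C[Si](C)(C)OC(C)(C)/C=C/[Zr](Cl)(C1C=CC=C1)C1C=CC=C1 | intermediate
16 | methyl[(E)-3-methyl-3-(trimethylsilyloxy)but-1-enyl]zinc | C[Zn]/C=C/C(C)(C)O[Si](C)(C)C | intermediate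
17 | (1S,3S,4S,6S)-4-[(4E)-3-hydroxy-6-methyl-6-(trimethylsilyloxy)hepta-1,4-dien-2-yl]-1-methyl-2-oxo-7-oxabicyclo[4.1.0]heptan-3-yl (E)-2-methylbut-2-enoate, both carbinol epimers | C=C(C(O)/C=C/C(C)(C)O[Si](C)(C)C)[C@@H]1C[C@@H]2O[C@]2(C)C(=O)[C@H]1OC(=O)/C(C)=C/C | intermediate
18 | (1S,3S,4S,6S)-1-methyl-4-[(4E)-6-methyl-3-oxo-6-(trimethylsilyloxy)hepta-1,4-dien-2-yl]-2-oxo-7-oxabicyclo[4.1.0]heptan-3-yl (E)-2-methylbut-2-enoate | C=C(C(=O)/C=C/C(C)(C)O[Si](C)(C)C)[C@@H]1C[C@@H]2O[C@]2(C)C(=O)[C@H]1OC(=O)/C(C)=C/C | intermediate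
19 | CNP0263368.1, (1S,3S,4S,6S)-4-[(4E)-6-hydroxy-6-methyl-3-oxohepta-1,4-dien-2-yl]-1-methyl-2-oxo-7-oxabicyclo[4.1.0]heptan-3-yl (E)-2-methylbut-2-enoate | C=C(C(=O)/C=C/C(C)(C)O)[C@@H]1C[C@@H]2O[C@]2(C)C(=O)[C@H]1OC(=O)/C(C)=C/C | target

Total step count: 11. Longest linear sequence: 11 steps (1 to 19). Compounds 9 and 14 are purchased.

Steps most likely to fail

**Step 8.**
- What may go wrong: the epoxide migration may stall because the anti alignment of alkoxide and oxirane C–O bond is imperfect in the bicyclic frame. The wrong ring bond may migrate. The formyl group may be lost through attack of adventitious hydroxide. The acyloin may transpose before it is trapped.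
- Fallback: it sets out from 8 and comes back at 12. It gives up the epoxide migration and builds the oxirane on the six-membered ring after the ring enlargement.
- Appel-type iodination with inversion (I2, PPh3, imidazole, toluene) should give the epoxy iodide F1.
- Zinc dust (NH4Cl, EtOH) should open the oxirane reductively to the tertiary allylic hydroxy aldehyde F2, with the alkene fixed between C3 and C4.
- A chelating Lewis acid (Sc(OTf)3 cat., CH2Cl2) should induce the same α-ketol ring enlargement. It now runs reversibly toward the conjugated enone as the thermodynamic sink and should give the trans-hydroxy enone F3.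
- Acylation with 9 (pyridine, DMAP) should give the enone tiglate F4.
- Luche reduction should give the allylic alcohol F5, with the hydroxyl cis to the isopropenyl group.
- VO(acac)2 with t-BuOOH should deliver oxygen syn to that hydroxyl and give the epoxy alcohol F6.
- Dess–Martin oxidation then returns to 12.

**Step 9.**
- What may go wrong: oxidation at the ring methine or at the tiglate methyl groups may compete, conversion of the 1,1-disubstituted alkene may be sluggish, and over-oxidation may lower the throughput.
- Fallback: it sets out from 12 and comes back at 13. It replaces oxygen transfer by halogen transfer.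
- Ene-type chlorination with hypochlorous acid made from NaOCl and CeCl3·7H2O (CH2Cl2–H2O, 0 °C) should give the allylic chloride F7.
- A Kornblum-type oxidation with N-methylmorpholine N-oxide (MeCN, rt) then gives 13.

**Step 6.**
- What may go wrong: conjugate addition at the fully substituted β-carbon next to the silyloxy group may be slow, so that 1,2-attack on the formyl group and oxidative deformylation take over.
- Fallback: it sets out from 6 and comes back at 7. It moves the epoxidation to the alcohol oxidation level and to an electrophilic, directed oxidant.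
- Reduction with i-Bu2AlH (CH2Cl2, −78 °C) should give the allylic alcohol F8.
- VO(acac)2 with t-BuOOH should epoxidise only this allylic alkene, from the face opposite to the silyloxy and isopropenyl groups, to give the epoxy alcohol F9.
- Dess–Martin oxidation then gives 7.

Further compounds
F1 | step 8 | epoxy iodide, 4-iodo-5-methyl-2-(prop-1-en-2-yl)-6-oxabicyclo[3.1.0]hexane-1-carbaldehyde, iodine trans to isopropenyl | O=C[C@@]12O[C@]1(C)[C@H](I)C[C@H]2C(C)=C
F2 | step 8 | tertiary allylic hydroxy aldehyde, 1-hydroxy-2-methyl-5-(prop-1-en-2-yl)cyclopent-2-ene-1-carbaldehyde, OH trans to isopropenyl | O=C[C@@]1(O)C(C)=CC[C@H]1C(C)=C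
F3 | step 8 | trans-hydroxy enone, (5S,6S)-6-hydroxy-2-methyl-5-(prop-1-en-2-yl)cyclohex-2-en-1-one | C=C(C)[C@@H]1CC=C(C)C(=O)[C@H]1O
F4 | step 8 | enone tiglate, (E)-2-methylbut-2-enoate of F3 | C=C(C)[C@@H]1CC=C(C)C(=O)[C@H]1OC(=O)/C(C)=C/C
F5 | step 8 | allylic alcohol, 2-hydroxy-3-methyl-6-(prop-1-en-2-yl)cyclohex-3-en-1-yl (E)-2-methylbut-2-enoate, OH cis to isopropenyl and trans to the ester | C=C(C)[C@@H]1CC=C(C)[C@H](O)[C@H]1OC(=O)/C(C)=C/C
F6 | step 8 | epoxy alcohol, 2-hydroxy-1-methyl-4-(prop-1-en-2-yl)-7-oxabicyclo[4.1.0]heptan-3-yl (E)-2-methylbut-2-enoate, oxirane, OH and isopropenyl on one face | C=C(C)[C@@H]1C[C@@H]2O[C@]2(C)[C@H](O)[C@H]1OC(=O)/C(C)=C/C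
F7 | step 9 | allylic chloride, (1S,3S,4S,6S)-4-(3-chloroprop-1-en-2-yl)-1-methyl-2-oxo-7-oxabicyclo[4.1.0]heptan-3-yl (E)-2-methylbut-2-enoate | C=C(CCl)[C@@H]1C[C@@H]2O[C@]2(C)C(=O)[C@H]1OC(=O)/C(C)=C/C
F8 | step 6 | allylic alcohol, [(3S,5S)-3-(tert-butyldimethylsilyloxy)-2-methyl-5-(prop-1-en-2-yl)cyclopent-1-en-1-yl]methanol | OCC1=C(C)[C@@H](O[Si](C)(C)C(C)(C)C)C[C@H]1C(C)=C
F9 | step 6 | epoxy alcohol, [4-(tert-butyldimethylsilyloxy)-5-methyl-2-(prop-1-en-2-yl)-6-oxabicyclo[3.1.0]hexan-1-yl]methanol, oxirane trans to silyloxy and isopropenyl | OC[C@@]12O[C@]1(C)[C@@H](O[Si](C)(C)C(C)(C)C)C[C@H]2C(C)=C
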